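## Retrosynthetic overview
- Vitedoin A is obtained by chemoselective reduction of the saturated CHO and removal of two aryl TBS groups from a trans-1-aryl-1,2-dihydronaphthalene-2,3-dicarbaldehyde.
- That dialdehyde comes from a one-pot cascade. An amine-catalysed enantioselective alkylation of succinaldehyde by a benzhydryl cation, which desymmetrises the dialdehyde, forms C1–C2. An intramolecular aldol condensation onto the ring-A CHO then forms C3=C4 and closes the only new ring.
- The benzhydryl precursor is the diaryl carbinol from directed ortho-lithiation of TBS-vanillin at C-2 (between CHO and OMe) and addition to a second molecule of TBS-vanillin. Vanillin supplies both aryl rings, and succinaldehyde comes from 2,5-dimethoxytetrahydrofuran.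

**Assumptions**
- The target is the trans (1S,2R) isomer, which I confirmed from the SMILES: the C1 aryl and C2 CH2OH lie on opposite faces of the ring.
- The α-amino-alkoxide and the 3-OMe cooperatively direct lithiation to C-2.
- The (R)-diarylprolinol catalyst is expected to give the (1S,2R) sense by analogy with syn-selective Hayashi–Jørgensen enamine additions.
- The o-(hydroxy(aryl)methyl)benzaldehyde 4 may exist partly as its cyclic lactol. It ionises to the same cation, so the open form is drawn.

## Route

**Step 1**
Reactants: 1 (vanillin, 4-hydroxy-3-methoxybenzaldehyde)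
Product: 2 (4-O-TBS-vanillin, 4-(tert-butyldimethylsilyloxy)-3-methoxybenzaldehyde)
Conditions: TBSCl, imidazole, DMF, 0 °C → rt
Reagents that add atoms: TBSCl, CC(C)(C)[Si](C)(C)Cl
Why: Silylation masks the acidic phenol so that it survives the organolithium. The TBS ether is removable at the end under mild buffered fluoride.

**Step 2**
Reactants: 2 (4-O-TBS-vanillin)
Product: 3 (C-2 lithiated α-amino-alkoxide of 2)
Conditions: LiN(Me)CH2CH2NMe2 (1.1 equiv), THF, −20 °C, 15 min; then n-BuLi (1.5 equiv), −20 °C, 3 h
Reagents that add atoms: lithium N,N,N′-trimethylethylenediamide, CN(C)CCN(C)[Li]; n-BuLi, CCCC[Li] (supplies the aryl Li)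
Why: Comins α-amino-alkoxide directed ortho-metalation (aldehyde protected in situ as a lithium aminal alkoxide) is reinforced by the adjacent 3-OMe, so it should lithiate the doubly flanked C-2. This sets the unusual 7-OH/8-OMe pattern of the target.

**Step 3**
Reactants: 3 (aryllithium from Step 2, generated in the same pot); 2 (4-O-TBS-vanillin, 1.6 equiv, as electrophile)
Product: 4 (rac-2-[(4-TBSO-3-methoxyphenyl)(hydroxy)methyl]-4-TBSO-3-methoxybenzaldehyde)
Conditions: 2, THF, −78 °C → 0 °C; then 1 M aq. HCl, 0 °C, 10 min
Reagents that add atoms: water, O (aqueous HCl work-up hydrolyses the aminal alkoxide back to CHO)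
Why: Nucleophilic 1,2-addition of the aryllithium to the aldehyde of a second molecule of 2 joins the two vanillin units. The carbinol centre is racemic but is destroyed by ionisation in Step 5. The ring-A aldehyde is regenerated on work-up.

**Step 4**
Reactants: 5 (2,5-dimethoxytetrahydrofuran)
Product: 6 (succinaldehyde)
Conditions: H2O, 0.1 M HCl, 60 °C, 2 h; neutralise to pH ~6 and use immediately
Reagents that add atoms: water, O
Why: Acid hydrolysis of the cyclic bis-acetal releases the masked symmetric 1,4-dialdehyde (the standard Robinson–Clauson-Kaas-type unmasking).

**Step 5**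
Reactants: 4 (diaryl carbinol-aldehyde); 6 (succinaldehyde)
Product: 7 ((1S,2R)-1-(4-TBSO-3-methoxyphenyl)-7-TBSO-8-methoxy-1,2-dihydronaphthalene-2,3-dicarbaldehyde)
Conditions: 6 (3 equiv), (R)-diphenylprolinol TMS ether (20 mol%), (PhO)2P(O)OH (20 mol%), HFIP/MeCN 1:4, 25 °C, 24 h; then piperidine/AcOH (20 mol% each), 50 °C, 8 h
Reagents that add atoms: none (the catalysts and additives are not incorporated)
Why: Proposed new method: in HFIP with the Brønsted acid, the p-siloxy benzhydrol 4 ionises to a siloxy-stabilised benzhydryl cation (loss of water). The chiral enamine of succinaldehyde, which desymmetrises the dialdehyde, attacks this cation on the face set by the bulky diarylprolinol group. This sets C-1 and the syn-type C-2 configuration, which corresponds to the trans (1S,2R) ring relationship. The closest known reactions are Hayashi–Jørgensen enamine additions to nitro-olefins and amine-catalysed SN1-type alkylations of aldehydes with benzhydryl cations and p-quinone methides. The second enamine, formed at the other CHO, then undergoes intramolecular aldol condensation onto the ring-A CHO. This closes the six-membered ring and forms the conjugated enal C3=C4. C-2, α to the saturated CHO, can equilibrate to the thermodynamic trans arrangement under the weakly basic conditions, while C-1 is not epimerisable. Any adventitious loss of the pendant-ring TBS group converges on the same final product after Step 7.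

**Step 6**
Reactants: 7
Product: 8 ((1S,2R)-2-(hydroxymethyl)-1-(4-TBSO-3-methoxyphenyl)-7-TBSO-8-methoxy-1,2-dihydronaphthalene-3-carbaldehyde)
Conditions: NaBH(OAc)3 (1.1 equiv), MeCN/AcOH 20:1, 0 °C, 30 min
Reagents that add atoms: none (hydride only)
Why: Triacetoxyborohydride is a mild, non-basic reductant that prefers the more electrophilic aliphatic aldehyde over the conjugated, aryl-deactivated enal (chemoselective aldehyde reduction). The acidic medium avoids epimerisation at C-2, and the step fixes the C-2 CH2OH.

**Step 7**
Reactants: 8
Product: 9 (Vitedoin A)
Conditions: TBAF (2.4 equiv), AcOH (2.4 equiv), THF, 0 °C, 30 min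
Reagents that add atoms: none (the silyl groups are removed; only H is added)
Why: Buffered fluoride desilylation cleaves both aryl TBS ethers. The enal, primary alcohol and methyl ethers are untouched, and no stereocentre is affected.

## Compound list
1 | vanillin | COc1cc(C=O)ccc1O | starting material
2 | 4-O-TBS-vanillin | COc1cc(C=O)ccc1O[Si](C)(C)C(C)(C)C | intermediate
3 | C-2 lithiated lithium α-amino-alkoxide of 2 | [Li]c1c(C(O[Li])N(C)CCN(C)C)ccc(O[Si](C)(C)C(C)(C)C)c1OC | intermediate (generated in situ)
4 | rac-diaryl carbinol-aldehyde | COc1cc(C(O)c2c(C=O)ccc(O[Si](C)(C)C(C)(C)C)c2OC)ccc1O[Si](C)(C)C(C)(C)C | intermediate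
5 | 2,5-dimethoxytetrahydrofuran | COC1CCC(OC)O1 | starting material
6 | succinaldehyde | O=CCCC=O | intermediate (from 5)
7 | (1S,2R)-bis-TBS dihydronaphthalene-2,3-dicarbaldehyde | COc1cc([C@H]2c3c(ccc(O[Si](C)(C)C(C)(C)C)c3OC)C=C(C=O)[C@@H]2C=O)ccc1O[Si](C)(C)C(C)(C)C | intermediate
8 | (1S,2R)-bis-TBS hydroxy-aldehyde | COc1cc([C@H]2c3c(ccc(O[Si](C)(C)C(C)(C)C)c3OC)C=C(C=O)[C@@H]2CO)ccc1O[Si](C)(C)C(C)(C)C | intermediate
9 | Vitedoin A | COc1cc([C@H]2c3c(ccc(O)c3OC)C=C(C=O)[C@@H]2CO)ccc1O | target

**Total steps:** 7 (Steps 2 and 3 are telescoped in one pot). **Longest linear sequence:** 6 (1 → 2 → 3 → 4 → 7 → 8 → 9).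

## Three steps most likely to fail
1. **Step 5** (ionisation, enantio- and diastereoselectivity, aldol stage): the ortho-substituted benzhydryl cation may ionise poorly or give low ee/dr, and the 1,2-dihydro enal could isomerise to the conjugated 1,4-dihydro isomer.
   - Fallback: use a stepwise route. Add a chiral enolate of 4,4-dimethoxybutanoate (Evans N-acyl-oxazolidinone) to the preformed p-quinone methide of 4, reduce the auxiliary to CH2OH, then unmask the acetal and close the ring by aldol condensation onto the ring-A CHO.
2. **Steps 2/3** (C-2 regioselectivity of lithiation): lithiation at C-6 instead of C-2 would give the wrong (6-OMe-type) isomer.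
   - Fallback: block C-6 with Br (bromination of 2), do the lithiation/addition, then remove the Br by hydrodebromination before the cascade. Alternatively, prepare the C-2 aryl-metal by halogen–metal exchange from a pre-installed 2-bromo derivative.
3. **Step 6** (chemoselectivity and C-2 integrity): over-reduction of the enal, or epimerisation at C-2.
   - Fallback: alkylate with 4,4-dimethoxybutanal instead of succinaldehyde, so only one free CHO is present. Reduce that CHO in situ with NaBH4 to CH2OH, then unmask the acetal with acid and close the ring by aldol condensation onto the ring-A CHO. C-2 is then locked as CH2OH, and only desilylation remains.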